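- You read the flask at 40 min, so the first thing to find out is whether that is a long time for this flask.

| flask | starting material | remark | time |
|---|---|---|---|
| larch | 0.0010 M | the very flask that is asked about, followed so far |  |
| birch | 6.7 × 10⁻⁴ M | run made earlier |  |
| flask | 0.0010 M |  | 40 min |

| run | time / min | target / % | isomer of the product A / % |
|---|---|---|---|
| larch | 0.500 | 27.5 | 41.7 |
| larch | 1.00 | 18.5 | 60.3 |
| larch | 2.00 | 11.6 | 74.8 |
| larch | 4.00 | 5.2 | 79.5 |
| larch | 8.00 | 7.2 | 81.6 |
| birch | 8.00 | 6.9 | 81.1 |
| birch | 15.0 | 8.7 | 79.0 |
| birch | 25.0 | 7.5 | 78.5 |
| birch | 30.0 | 8.0 | 77.8 |
| birch | 40.0 | 7.6 | 78.7 |

(standard deviation of a reading: 1 percentage point)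

* at 40 min, what has stopped the reaction, if anything has (all of the starting material has reacted / forward and back rates have come level / it is still moving)
* amount of target at 40 min, in percent of the starting material charged
* amount of isomer of the product A at 40 min, in percent of the starting material charged

- what may be going on: starting material <-> target; starting material <-> isomer of the product A; starting material <-> isomer of the product B; starting material <-> dormant form
- the reaction counts as stopped when no species that holds the starting material changes by six tenths of a point or more over the second half of the time

- In the birch run, [isomer of the product A] stays flat within the scatter from 15.0 min on and reads 78.7 % at 40.0 min, so any slow drift up to that time is already inside this level.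
- In the larch run, [isomer of the product A] lies 37 percentage points below that level at 0.500 min and 18 points below it at 1.00 min.
- A gap that closes by first-order relaxation loses the same share in each equal stretch of time, so these two readings give a settling half-time of 0.496 min, the time that halves the gap.
- Your reading time is the other time that counts, and it is 80.6 settling half-times long.
- At 8.00 min, the larch run and the birch run read 81.6 % and 81.1 % of isomer of the product A, within the scatter, so I expect the flask to stand level at the last birch readings, 7.6 % target and 78.7 % isomer of the product A.
- The forecast, slightly apart from my figures, gives 7.9 % target, 78.3 % isomer of the product A and forward and back rates have come level: “Nothing has run out, so this is equilibrium, not exhaustion.”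
- The flask gives 7.88 % target and 78.8 % isomer of the product A at 40 min: forward and back rates have come level.

    starting material ⇌ target (K = 1.70, k = 0.420 s⁻¹)
    starting material ⇌ isomer of the product A (K = 17.0, k = 0.0670 s⁻¹)
    starting material ⇌ isomer of the product B (K = 0.880, k = 0.00190 s⁻¹)
    starting material ⇌ dormant form (K = 1.00, k = 0.0750 s⁻¹)

- In the flask, the step from starting material to isomer of the product A did half of its turnover by 0.443 min, far earlier than 40 min, and its backward turnover came to 90 % of its forward one. The neighbour flask with 0.0025 M of starting material, read after the same 80.6 settling half-times of this flask, stands at 7.88 % target and 78.8 % isomer of the product A.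

All runs were computed on assumed constants, noise included.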